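**Retrosynthetic overview**
1. Target 25 ⇐ protected pentacycle 23; rings C and D are closed together from the tertiary C8 radical of the ring A/B compound 22: C8–C14 (6-endo onto a silyl enol ether), then C13–C16 (5-exo-dig onto the propargyl alkyne).
2. C8 carbinol ⇐ propargylation of ring B β-keto ester 19 ⇐ Dieckmann closure (C6–C8) ⇐ ester-enolate aldol (C9–C10) of fragment 15 with ring A keto lactone 11, the lactone moving from O2 to O10.
3. 11 ⇐ 1-methylcyclohexa-2,5-diene-1-carboxylic acid 3 by desymmetrizing bromolactonization (C4), radical allylation (C5), β-epoxidation and C19-assisted epoxide opening (2α-O, 3β-OH).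
4. Ring order: A (with temporary lactones) → B → C and D in one radical step.

Assumption: the target SMILES is read as the 2α,3β,13-triol (2-epi-GA8, trans-diaxial diol); gibberellane atom numbers C1–C19 are used for all intermediates (α = face of the C19 lactone bridge, β = opposite face); (DHQD)2PHAL is taken to give the enantiomer drawn, otherwise (DHQ)2PHAL is used.

**Step 1**
Reactants: 1 cyclohexa-1,4-diene
Product: 3 1-methylcyclohexa-2,5-diene-1-carboxylic acid, via lithium cyclohexa-2,5-diene-1-carboxylate 2 (not isolated)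
Conditions: s-BuLi, TMEDA, THF, −78 °C; CO2, then Ar purge; LiN(i-Pr)2 (1.2 equiv), −78 → 0 °C; MeI; 1 M HCl
Reagents that add atoms: carbon dioxide, O=C=O; iodomethane, CI
Why: Deprotonation of the doubly allylic CH2, carboxylation, and α-methylation of the carboxylate dianion (the dienolate of a Birch reductive alkylation) give the achiral, symmetric acid; no stereocentre is formed.

**Step 2**
Reactants: 3 1-methylcyclohexa-2,5-diene-1-carboxylic acid
Product: 4 (1S,5S,8S)-8-bromo-1-methyl-6-oxabicyclo[3.2.1]oct-2-en-7-one (lactone O on C10 α, 5β-Br)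
Conditions: NBS (1.2 equiv), (DHQD)2PHAL (10 mol%), CHCl3/hexane 1:1, −40 °C
Reagents that add atoms: N-bromosuccinimide, O=C1CCC(=O)N1Br
Why: Catalytic asymmetric desymmetrizing bromolactonization: the catalyst selects one of the two enantiotopic alkenes and the carboxylate adds anti to the bromonium ion, which sets C4 absolutely and C10/C5 relative to it.

**Step 3**
Reactants: 4 ring A bromolactone
Product: 5 8-allyl-1-methyl-6-oxabicyclo[3.2.1]oct-2-en-7-one, allyl on the one-carbon bridge syn to the lactone bridge (5α-allyl)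
Conditions: allyltributylstannane (2 equiv), AIBN (0.2 equiv), PhH, 80 °C
Reagents that add atoms: allyltributylstannane, C=CC[Sn](CCCC)(CCCC)CCCC
Why: Keck radical allylation (SH2' chain): the C5 bridge radical is expected to be trapped on the face of the hydrogen-free lactone bridge, giving the α-allyl group, and this centre is in any case re-equilibrated in step 8.

**Step 4**
Reactants: 5 allyl lactone
Product: 6 2β,3β-epoxide of 5 (epoxide on the face of the one-carbon bridge)
Conditions: mCPBA (1.05 equiv), NaHCO3, CH2Cl2, 0 °C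
Reagents that add atoms: mCPBA, OOC(=O)c1cccc(Cl)c1
Why: Prilezhaev epoxidation: the cis-disubstituted ring alkene reacts much faster than the terminal allyl alkene, and the lactone bridge covers the α face, so oxygen is delivered to the β face.

**Step 5**
Reactants: 6 epoxy lactone
Product: 7 methyl 5α-allyl-2β,3β-epoxy-10α-hydroxy-4β-methylcyclohexane-4α-carboxylate (gibberellane numbers)
Conditions: NaOMe (0.3 equiv), MeOH, 0 °C; NH4Cl
Reagents that add atoms: methanol, CO
Why: Transesterification of the strained bridged lactone frees the C10 hydroxyl without touching the stereocentres; no other ester is present that could re-lactonize with it.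

**Step 6**
Reactants: 7 hydroxy ester
Product: 8 methyl 5α-allyl-2β,3β-epoxy-4β-methyl-10-oxocyclohexane-4α-carboxylate
Conditions: Dess–Martin periodinane (1.3 equiv), NaHCO3, CH2Cl2, 23 °C
Reagents that add atoms: none
Why: Dess–Martin oxidation under buffered, non-basic conditions gives the C10 ketone without opening the β,γ-epoxide.

**Step 7**
Reactants: 8 epoxy ketone
Product: 10 methyl 2β,3β-epoxy-5α-(2-methoxy-2-oxoethyl)-4β-methyl-10-oxocyclohexane-4α-carboxylate, via methoxy hydroperoxide 9 (not isolated)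
Conditions: O3, NaHCO3, CH2Cl2/MeOH 5:1, −78 °C; then Ac2O, pyridine, 0 → 23 °C
Reagents that add atoms: ozone, [O-][O+]=O; methanol, CO
Why: Ozonolysis of the only alkene in methanol gives the Criegee methoxy hydroperoxide, which is dehydrated to the methyl ester (Schreiber work-up), so the allyl group becomes C6–C7.

**Step 8**
Reactants: 10 epoxy keto diester
Product: 11 ring A keto lactone: C19→O–C2 (2α) γ-lactone, 3β-OH, 10-oxo, 5α-CH2CO2Me, 4β-Me
Conditions: camphorsulfonic acid (0.2 equiv), MeCN/H2O 10:1, 40 °C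
Reagents that add atoms: water, O
Why: Acid-catalysed epoxide opening with neighbouring-group participation of the C19 ester carbonyl (5-exo, trans-diaxial, Fürst–Plattner) puts oxygen on C2 from the α face and leaves the 3β-OH, while C5 (α to the ketone) equilibrates through the enol to the equatorial α side chain.

**Step 9**
Reactants: 12 acetone; 13 methyl acrylate
Product: 14 methyl 5-oxohexanoate
Conditions: pyrrolidine (0.2 equiv), AcOH (0.2 equiv), acetone (10 equiv, neat), 60 °C, sealed tube
Reagents that add atoms: none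
Why: Stork enamine Michael addition of the acetone enamine to the acrylate; no stereocentre.

**Step 10**
Reactants: 14 methyl 5-oxohexanoate
Product: 15 methyl 5-[(tert-butyldimethylsilyl)oxy]hex-5-enoate
Conditions: LiN(i-Pr)2 (1.05 equiv), THF, −78 °C; t-BuMe2SiOTf (1.05 equiv)
Reagents that add atoms: tert-butyldimethylsilyl trifluoromethanesulfonate, CC(C)(C)[Si](C)(C)OS(=O)(=O)C(F)(F)F
Why: Kinetic deprotonation of the more acidic methyl ketone at CH3 and O-silylation give the terminal silyl enol ether (C13=C14).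

**Step 11**
Reactants: 15 silyl enol ether ester; 11 ring A keto lactone
Product: 18 aldol–lactone diester: 19,10-lactone, 2α,3β-bis(triethylsilyloxy), 5α-CH2CO2Me, C10 bearing CH(CO2Me)CH2CH2C(OSiMe2t-Bu)=CH2 (C9 mainly 9β-H), via lithium ester enolate 16 (not isolated), via dilithium 2,3-dialkoxide 17 (not isolated)
Conditions: 15 (2.3 equiv), LiN(i-Pr)2 (2.3 equiv), THF/DMPU 4:1, −78 °C; add 11, −78 °C, 1 h; Et3SiOTf (3 equiv), −78 → −40 °C; NaHCO3
Reagents that add atoms: triethylsilyl trifluoromethanesulfonate, CC[Si](CC)(CC)OS(=O)(=O)C(F)(F)F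
Why: Ester-enolate aldol addition to the bicyclic ketone from its open β face (the α face is covered by the lactone bridge), the Z(O)-enolate giving the syn C9 adduct through a closed transition state; the new 10α-alkoxide lies 1,3-diaxial to C19 and translactonizes (O2 → O10), and both free alkoxides are capped as silyl ethers.

**Step 12**
Reactants: 18 aldol–lactone diester
Product: 19 ring A/B β-keto ester: 8-oxo, 6β-CO2Me, 9β-H with the C9 side chain α, 19,10-lactone, 2α,3β-bis(triethylsilyloxy)
Conditions: NaN(SiMe3)2 (2.1 equiv), THF, −78 → −20 °C; AcOH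
Reagents that add atoms: none
Why: Dieckmann condensation: only closure of the C6 enolate onto the C8 ester gives a β-keto ester that is held as its enolate, so ring B forms C6–C8; C6 (ester trans to C4) and C9 (epimerizable α to the ketone; side chain cis to the lactone oxygen, trans to C1) settle in their more stable configurations.

**Step 13**
Reactants: 19 ring A/B β-keto ester; 20 propargyl bromide
Product: 21 C8 tertiary homopropargylic alcohol (8-hydroxy-8-propargyl, C8 epimers)
Conditions: indium powder, THF/H2O 1:1, 23 °C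
Reagents that add atoms: none
Why: Barbier propargylation: the allenylindium species adds to the ketone (SE2') to give the homopropargylic alcohol; the C8 configuration is irrelevant because C8 becomes a radical.

**Step 14**
Reactants: 21 tertiary alcohol
Product: 22 tert-alkyl N-phthalimidoyl oxalate of 21
Conditions: N-phthalimidoyl chlorooxalate (2 equiv), Et3N, DMAP (cat.), THF, −78 → 0 °C
Reagents that add atoms: N-phthalimidoyl chlorooxalate, O=C(Cl)C(=O)ON1C(=O)c2ccccc2C1=O
Why: O-Acylation of the tertiary alcohol gives a redox-active oxalate, a known precursor of tertiary alkyl radicals.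

**Step 15**
Reactants: 22 N-phthalimidoyl oxalate
Product: 23 methyl ester of the target with 2α,3β-bis(triethylsilyl) and 13-(tert-butyldimethylsilyl) ethers
Conditions: Ru(bpy)3(PF6)2 (2 mol%), Hantzsch ester (1.5 equiv), i-Pr2NEt·HBF4 (1 equiv), THF/CH2Cl2 1:1 (5 mM), blue LEDs, 25 °C
Reagents that add atoms: none
Why: Proposed new method: photoreductive fragmentation of the oxalate (loss of two CO2) gives the tertiary C8 radical, which adds 6-endo-trig to the CH2 end of the silyl enol ether on the face of the C9 side chain (ring C cis-fused to ring B, so C14 is α and C15 β); the resulting α-silyloxy C13 radical closes ring D by 5-exo-dig addition to the alkyne and the vinyl radical takes H from the Hantzsch ester to give the exocyclic methylene; the closest known reactions are Giese additions of tertiary radicals from N-phthalimidoyl oxalates and ketyl–alkyne cyclizations to the bicyclo[3.2.1]octane of gibberellins.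

**Step 16**
Reactants: 23 protected methyl ester
Product: 24 7-carboxylic acid with the three silyl ethers intact
Conditions: n-PrSLi (6 equiv), HMPA, 25 °C; cold 0.5 M HCl
Reagents that add atoms: none
Why: SN2 O-demethylation of the hindered methyl ester by thiolate leaves the lactone closed and the silyl ethers in place, so no acyl migration is possible.

**Step 17**
Reactants: 24 silylated acid
Product: 25 target, 2α,3β,13-trihydroxy-19,10-lactone-7-acid (CNP0265952.2)
Conditions: HF·pyridine, pyridine/THF, 0 → 40 °C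
Reagents that add atoms: none
Why: Fluoride-mediated global desilylation under mildly acidic, non-equilibrating conditions frees the three hydroxyls without translactonization or rearrangement of the 13-hydroxy-16-ene unit.

**Compound list**
1 | cyclohexa-1,4-diene | C1=CCC=CC1 | starting material
2 | lithium cyclohexa-2,5-diene-1-carboxylate | [Li+].[O-]C(=O)C1C=CCC=C1 | intermediate
3 | 1-methylcyclohexa-2,5-diene-1-carboxylic acid | CC1(C(=O)O)C=CCC=C1 | intermediate
4 | (1S,5S,8S)-8-bromo-1-methyl-6-oxabicyclo[3.2.1]oct-2-en-7-one | [C@@H]12CC=C[C@@](C)(C(=O)O1)[C@@H]2Br | intermediate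
5 | 8-allyl lactone, allyl syn to the lactone bridge (5α) | [C@@H]12CC=C[C@@](C)(C(=O)O1)[C@H]2CC=C | intermediate
6 | 2β,3β-epoxide of 5 | [C@@H]12C[C@@H]3O[C@@H]3[C@@](C)(C(=O)O1)[C@H]2CC=C | intermediate
7 | methyl 5α-allyl-2β,3β-epoxy-10α-hydroxy-4β-methylcyclohexane-4α-carboxylate | [C@H]1(O)C[C@@H]2O[C@@H]2[C@@](C)(C(=O)OC)[C@H]1CC=C | intermediate
8 | 10-ketone of 7 | O=C1C[C@@H]2O[C@@H]2[C@@](C)(C(=O)OC)[C@H]1CC=C | intermediate
9 | methoxy hydroperoxide from ozonolysis of 8 | O=C1C[C@@H]2O[C@@H]2[C@@](C)(C(=O)OC)[C@H]1CC(OC)OO | intermediate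
10 | epoxy keto diester (5α-CH2CO2Me) | O=C1C[C@@H]2O[C@@H]2[C@@](C)(C(=O)OC)[C@H]1CC(=O)OC | intermediate
11 | ring A keto lactone (19→2α lactone, 3β-OH, 10-oxo, 5α-CH2CO2Me) | O=C1C[C@H]2OC(=O)[C@](C)([C@H]2O)[C@H]1CC(=O)OC | intermediate
12 | acetone | CC(C)=O | starting material
13 | methyl acrylate | C=CC(=O)OC | starting material
14 | methyl 5-oxohexanoate | CC(=O)CCCC(=O)OC | intermediate
15 | methyl 5-[(tert-butyldimethylsilyl)oxy]hex-5-enoate | C=C(O[Si](C)(C)C(C)(C)C)CCCC(=O)OC | intermediate
16 | lithium ester enolate of 15 | [Li+].[O-]C(OC)=CCCC(=C)O[Si](C)(C)C(C)(C)C | intermediate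
17 | dilithium 2α,3β-dialkoxide of the 19,10-lactone aldol adduct | [Li+].[Li+].COC(=O)C(CCC(=C)O[Si](C)(C)C(C)(C)C)[C@@]12C[C@@H]([O-])[C@H]([O-])[C@@](C)(C(=O)O1)[C@H]2CC(=O)OC | intermediate
18 | aldol–lactone diester, 2α,3β-bis(triethylsilyl) ether (C9 not fixed) | COC(=O)C(CCC(=C)O[Si](C)(C)C(C)(C)C)[C@@]12C[C@@H](O[Si](CC)(CC)CC)[C@H](O[Si](CC)(CC)CC)[C@@](C)(C(=O)O1)[C@H]2CC(=O)OC | intermediate
19 | ring A/B β-keto ester (8-oxo, 6β-CO2Me, 9β-H) | C=C(O[Si](C)(C)C(C)(C)C)CC[C@H]1[C@@]23C[C@@H](O[Si](CC)(CC)CC)[C@H](O[Si](CC)(CC)CC)[C@@](C)(C(=O)O2)[C@H]3[C@H](C(=O)OC)C1=O | intermediate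
20 | propargyl bromide | BrCC#C | starting material
21 | 8-hydroxy-8-propargyl compound (C8 epimers) | C=C(O[Si](C)(C)C(C)(C)C)CC[C@H]1[C@@]23C[C@@H](O[Si](CC)(CC)CC)[C@H](O[Si](CC)(CC)CC)[C@@](C)(C(=O)O2)[C@H]3[C@H](C(=O)OC)C1(O)CC#C | intermediate
22 | N-phthalimidoyl oxalate of 21 | C=C(O[Si](C)(C)C(C)(C)C)CC[C@H]1[C@@]23C[C@@H](O[Si](CC)(CC)CC)[C@H](O[Si](CC)(CC)CC)[C@@](C)(C(=O)O2)[C@H]3[C@H](C(=O)OC)C1(OC(=O)C(=O)ON4C(=O)c5ccccc5C4=O)CC#C | intermediate
23 | target methyl ester, 2,3-bis(triethylsilyl) 13-(tert-butyldimethylsilyl) ether | C=C1C[C@]23C[C@@]1(O[Si](C)(C)C(C)(C)C)CC[C@H]2[C@@]12C[C@@H](O[Si](CC)(CC)CC)[C@H](O[Si](CC)(CC)CC)[C@@](C)(C(=O)O1)[C@H]2[C@@H]3C(=O)OC | intermediate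
24 | target acid, tris-silyl ether | C=C1C[C@]23C[C@@]1(O[Si](C)(C)C(C)(C)C)CC[C@H]2[C@@]12C[C@@H](O[Si](CC)(CC)CC)[C@H](O[Si](CC)(CC)CC)[C@@](C)(C(=O)O1)[C@H]2[C@@H]3C(=O)O | intermediate
25 | 2α,3β,13-trihydroxy C19-gibberellin 19,10-lactone 7-acid (CNP0265952.2) | C=C1C[C@]23C[C@@]1(O)CC[C@H]2[C@@]12C[C@@H](O)[C@H](O)[C@@](C)(C(=O)O1)[C@H]2[C@@H]3C(=O)O | target

**Step count**
Total steps: 17. Longest linear sequence: 15 (steps 1–8 and 11–17, from cyclohexa-1,4-diene).

**Three steps most likely to fail**

Step 15 (radical bicyclization). The nucleophilic tertiary radical may be reduced before it adds to the electron-rich silyl enol ether. The fallback sets out from 21 and closes the two rings by polar and ketyl chemistry. Burgess dehydration (PhMe, 50 °C) followed by K2CO3/MeOH gives the cyclopentene ester methyl ketone F1. KOt-Bu (t-BuOH/THF, 0 °C) closes ring C by intramolecular Michael addition of the methyl-ketone enolate onto C8 (6-exo, cis fusion), giving the ring C ketone F2. SmI2/HMPA/t-BuOH closes ring D by ketyl–alkyne cyclization to the 13-alcohol F3. t-BuMe2SiOTf/2,6-lutidine returns the route at 23.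

Step 11 (aldol with translactonization). Enolization or β-elimination of ketone 11 by the basic lithium enolate, or lactonization of O10 onto the C7 ester, may win. The fallback sets out from 11 and 15 and uses a Reformatsky reaction. Compound 11 is silylated (Et3SiOTf, 2,6-lutidine) to the 3-O-triethylsilyl keto lactone F5. The lithium enolate of 15 is brominated (BrCCl2CCl2Br) to the α-bromo ester F4. Zinc (Me3SiCl-activated, THF, reflux) joins them: the much less basic zinc enolate adds to C10, the alkoxide translactonizes as before, and Et3SiOTf capping returns the route at 18.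

Step 13 (Barbier propargylation). The enolized, hindered β-keto ester 19 may not accept the allenylindium reagent. The fallback sets out from 19 and brings the propargyl group in by cross-coupling. NaH/PhNTf2 gives the enol triflate F6. Negishi coupling with (3-trimethylsilylprop-2-ynyl)zinc bromide and Pd(PPh3)4 gives the silylpropargyl cyclopentene ester F7. K2CO3/MeOH removes the alkynyl silane and the silyl enol ether to give F1, which is carried through F2 and F3 as described for step 15 and returns the route at 23.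

**Further compounds**
F1 | step 15 | cyclopentene ester methyl ketone (C6=C8, 8-propargyl, 13-oxo side chain) | CC(=O)CC[C@H]1[C@@]23C[C@@H](O[Si](CC)(CC)CC)[C@H](O[Si](CC)(CC)CC)[C@@](C)(C(=O)O2)[C@H]3C(C(=O)OC)=C1CC#C
F2 | step 15 | ring C ketone (rings A, B, C closed, 13-oxo, 8β-propargyl) | C#CC[C@]23CC(=O)CC[C@H]2[C@@]12C[C@@H](O[Si](CC)(CC)CC)[C@H](O[Si](CC)(CC)CC)[C@@](C)(C(=O)O1)[C@H]2[C@@H]3C(=O)OC
F3 | step 15 | 13-alcohol (pentacyclic methyl ester, 2,3-bis(triethylsilyl) ether) | C=C1C[C@]23C[C@@]1(O)CC[C@H]2[C@@]12C[C@@H](O[Si](CC)(CC)CC)[C@H](O[Si](CC)(CC)CC)[C@@](C)(C(=O)O1)[C@H]2[C@@H]3C(=O)OC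
F4 | step 11 | methyl 2-bromo-5-[(tert-butyldimethylsilyl)oxy]hex-5-enoate | C=C(O[Si](C)(C)C(C)(C)C)CCC(Br)C(=O)OC
F5 | step 11 | 3-O-triethylsilyl keto lactone | O=C1C[C@H]2OC(=O)[C@](C)([C@H]2O[Si](CC)(CC)CC)[C@H]1CC(=O)OC
F6 | step 13 | enol triflate of 19 | C=C(O[Si](C)(C)C(C)(C)C)CC[C@H]1[C@@]23C[C@@H](O[Si](CC)(CC)CC)[C@H](O[Si](CC)(CC)CC)[C@@](C)(C(=O)O2)[C@H]3C(C(=O)OC)=C1OS(=O)(=O)C(F)(F)F
F7 | step 13 | silylpropargyl cyclopentene ester | C=C(O[Si](C)(C)C(C)(C)C)CC[C@H]1[C@@]23C[C@@H](O[Si](CC)(CC)CC)[C@H](O[Si](CC)(CC)CC)[C@@](C)(C(=O)O2)[C@H]3C(C(=O)OC)=C1CC#C[Si](C)(C)C
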